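**Assumption:** the target is taken exactly as the given SMILES, i.e. (2E,3R,4R,5aS,7S,9aS) in 1-benzoxepine numbering; the enantiomer of the chiral bromination catalyst in step 4 is the one that delivers the 6S bromide (to be confirmed on the product by X-ray anomalous dispersion).

## Retrosynthetic overview

- The oxirane is put on last, by α-face epoxidation of the 3,4-alkene of an (E)-2-(bromomethylidene)oxepine.
- The seven-membered ring B comes from ring expansion of a 2-ethynyl tetrahydropyran: the ring oxygen shifts 1,2 onto the activated alkyne, anti to the electrophile, which fixes the E bromoalkene.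
- Ring A and the six-membered precursor of ring B are formed together in one enantioselective bromonium cyclisation of dehydronerolidol (C–Br, C–C and C–O bonds, three stereocentres).
- Dehydronerolidol comes from ethynylmagnesium bromide and geranylacetone; geranylacetone from methylalumination of 6-methylhept-5-en-1-yne and addition to methyl vinyl ketone; the enyne from homoprenyl bromide and acetylide.
- Ring order: ring A plus tetrahydropyran, then expansion to the oxepane, then the oxirane.

## Route

Step 1
Reactants: 1 5-bromo-2-methylpent-2-ene; 2 lithium acetylide–ethylenediamine complex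
Product: 3 6-methylhept-5-en-1-yne
Conditions: DMSO, 10 °C to rt
Reagents that add atoms: none
Why: SN2 alkylation of the acetylide by the primary homoallylic bromide; no stereocentre is formed.

Step 2
Reactants: 3 6-methylhept-5-en-1-yne; 4 methyl vinyl ketone
Product: 6 (E)-6,10-dimethylundeca-5,9-dien-2-one (geranylacetone), via alkenylalane 5 (not isolated)
Conditions: Me3Al (2 equiv), Cp2ZrCl2 (20 mol %), CH2Cl2, 0 °C to rt; volatiles removed; then 4, CuBr·SMe2 (10 mol %), THF, −20 °C; H2O
Reagents that add atoms: trimethylaluminium C[Al](C)C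
Why: Zirconium-catalysed syn methylalumination (Negishi carboalumination) places Me and Al cis and so fixes the E trisubstituted alkene; the alkenyl group is then transferred 1,4 to the enone with retention (copper-catalysed conjugate addition).

Step 3
Reactants: 6 (E)-6,10-dimethylundeca-5,9-dien-2-one; 7 ethynylmagnesium bromide
Product: 8 (E)-3,7,11-trimethyldodeca-6,10-dien-1-yn-3-ol (racemic dehydronerolidol)
Conditions: THF, 0 °C to rt; H2O work-up
Reagents that add atoms: none
Why: 1,2-Addition of the alkynyl Grignard reagent to the methyl ketone; the new carbinol centre is racemic on purpose because it becomes sp2 in step 5.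

Step 4
Reactants: 8 (E)-3,7,11-trimethyldodeca-6,10-dien-1-yn-3-ol
Product: 9 (4aS,6S,8aS)-6-bromo-2-ethynyl-2,5,5,8a-tetramethyloctahydro-2H-chromene (both C2 epimers)
Conditions: DBDMH (1.1 equiv), N-triflyl thiophosphoramide of 3,3′-bis(2,4,6-triisopropylphenyl)-BINOL (10 mol %, enantiomer per the assumption), toluene/CH2Cl2, −90 °C
Reagents that add atoms: 1,3-dibromo-5,5-dimethylhydantoin CC1(C)N(Br)C(=O)N(Br)C1=O
Why: Catalyst-controlled enantioselective bromonium polyene cyclisation terminated by the tertiary hydroxyl: anti addition through a chair–chair array gives equatorial Br (6S) and the trans ring fusion (4a-H and 8a-Me trans), the catalyst choosing the face of the terminal alkene and thereby all three ring stereocentres.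

Step 5
Reactants: 9 (4aS,6S,8aS)-6-bromo-2-ethynyl-2,5,5,8a-tetramethyloctahydro-2H-chromene
Product: 11 (2E,5aS,7S,9aS)-7-bromo-2-(bromomethylidene)-3,6,6,9a-tetramethyl-2,5,5a,6,7,8,9,9a-octahydro-1-benzoxepine, via vinylmercury triflate 10 (not isolated)
Conditions: Hg(OTf)2 (1.05 equiv), 2,6-di-tert-butyl-4-methylpyridine (1.5 equiv), MeNO2/CH2Cl2, −40 °C; then NBS (1.05 equiv), −40 to 0 °C
Reagents that add atoms: N-bromosuccinimide O=C1CCC(=O)N1Br
Why: Proposed new method: Hg(OTf)2 π-activates the terminal alkyne so that its internal carbon becomes cationic, the ring oxygen bridges to it anti to mercury (alkylidene-oxiranium) and the tertiary propargylic C–O bond breaks to a 2-alkoxyallyl cation, a 1,2-shift of the ring oxygen that turns the tetrahydropyran into the oxepane (both C2 epimers converge), the hindered base removes a proton from the adjacent ring CH2 to give the diene, and NBS cleaves the C–Hg bond with retention so that O and Br end up trans (E); the closest known reactions are the oxiranium-mediated ring expansion of 2-(1-sulfonyloxyalkyl)tetrahydropyrans to oxepanes at an sp3 carbon and the anti oxymercuration of alkynols followed by halodemercuration.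

Step 6
Reactants: 11 (2E,5aS,7S,9aS)-7-bromo-2-(bromomethylidene)-3,6,6,9a-tetramethyl-2,5,5a,6,7,8,9,9a-octahydro-1-benzoxepine
Product: 12 (2E,3R,4R,5aS,7S,9aS)-7-bromo-2-(bromomethylidene)-3,4-epoxy-3,6,6,9a-tetramethyldecahydro-1-benzoxepine (CNP0375295.1)
Conditions: DMDO (1.1 equiv), acetone/CH2Cl2, −40 to −20 °C
Reagents that add atoms: dimethyldioxirane CC1(C)OO1
Why: Neutral electrophilic epoxidation in which the trisubstituted 3,4-alkene should react faster than the bromine-deactivated enol ether, and attack from the α-face, anti to the axial 9a- and 6-methyl groups of the trans-fused bicycle, sets 3R,4R.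

## Compound list

1 | 5-bromo-2-methylpent-2-ene | CC(C)=CCCBr | starting material
2 | lithium acetylide–ethylenediamine complex | [Li+].[C-]#C.NCCN | starting material
3 | 6-methylhept-5-en-1-yne | C#CCCC=C(C)C | intermediate
4 | methyl vinyl ketone (but-3-en-2-one) | CC(=O)C=C | starting material
5 | (E)-(2,6-dimethylhepta-1,5-dien-1-yl)dimethylalane | C[Al](C)/C=C(\C)CCC=C(C)C | intermediate
6 | (E)-6,10-dimethylundeca-5,9-dien-2-one (geranylacetone) | CC(=O)CC/C=C(\C)CCC=C(C)C | intermediate
7 | ethynylmagnesium bromide | C#C[Mg]Br | starting material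
8 | (E)-3,7,11-trimethyldodeca-6,10-dien-1-yn-3-ol, racemic at C3 | C#CC(C)(O)CC/C=C(\C)CCC=C(C)C | intermediate
9 | (4aS,6S,8aS)-6-bromo-2-ethynyl-2,5,5,8a-tetramethyloctahydro-2H-chromene, both C2 epimers | CC1(C)[C@@H](Br)CC[C@]2(C)OC(C)(C#C)CC[C@@H]12 | intermediate
10 | vinylmercury triflate: compound 11 with HgOTf in place of the vinylic bromine (Hg trans to the ring O) | CC1(C)[C@@H](Br)CC[C@]2(C)O/C(=C/[Hg]OS(=O)(=O)C(F)(F)F)C(C)=CC[C@@H]12 | intermediate
11 | (2E,5aS,7S,9aS)-7-bromo-2-(bromomethylidene)-3,6,6,9a-tetramethyl-2,5,5a,6,7,8,9,9a-octahydro-1-benzoxepine | CC1(C)[C@@H](Br)CC[C@]2(C)O/C(=C/Br)C(C)=CC[C@@H]12 | intermediate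
12 | (2E,3R,4R,5aS,7S,9aS)-7-bromo-2-(bromomethylidene)-3,4-epoxy-3,6,6,9a-tetramethyldecahydro-1-benzoxepine (CNP0375295.1) | CC1(C)[C@@H](Br)CC[C@]2(C)O/C(=C/Br)[C@]3(C)O[C@@H]3C[C@@H]12 | target

## Step count and risks

Total steps: 6. Longest linear sequence: 6 (from 1).

Steps most likely to fail:

**1. Step 5 (the proposed ring expansion).** Possible failures:
- a carbon (methyl or ring CH2) migrates instead of oxygen, giving a ring-contracted oxocarbenium ion;
- divalent mercury attacks the secondary bromide;
- the proton is lost from the methyl group, giving the exocyclic alkene isomer.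

A catalytic Ph3PAuNTf2/NBS variant was set aside because bromination of the gold acetylide would give the bromoalkyne and then the Z isomer.

Fallback by known reaction types, setting out from 6 and coming back at 11; it closes ring B directly as the seven-membered ring. Bromonium cyclisation of 6 (DBDMH and the catalyst of step 4), terminated by the ketone oxygen with loss of a proton, gives (4aS,6S,8aS)-6-bromo-2,5,5,8a-tetramethyl-4a,5,6,7,8,8a-hexahydro-4H-chromene F1. AcOH/THF/H2O hydrolyses the enol ether to 4-[(1S,3S,6S)-3-bromo-6-hydroxy-2,2,6-trimethylcyclohexyl]butan-2-one F2. Excess 7 adds to the ketone to give 5-[(1S,3S,6S)-3-bromo-6-hydroxy-2,2,6-trimethylcyclohexyl]-3-methylpent-1-yn-3-ol F3. Anti oxymercuration of the alkyne by the ring hydroxyl (7-exo-dig, Hg(OCOCF3)2, CH2Cl2) and cleavage of the vinylmercurial with NBS give (2E,5aS,7S,9aS)-7-bromo-2-(bromomethylidene)-3,6,6,9a-tetramethyldecahydro-1-benzoxepin-3-ol F4. Burgess dehydration of the tertiary alcohol then gives 11.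

**2. Step 4 (enantioselective bromocyclisation).** Termination by a tertiary alcohol under the chiral catalyst extends the phenol- and arene-terminated cases; ee or yield may be low. Fallback setting out from 8 and coming back at 9: racemic cyclisation with Et2SBr·SbCl5Br in MeNO2 at −25 °C gives 9 together with its mirror-image series (4aR,6R,8aR)-6-bromo-2-ethynyl-2,5,5,8a-tetramethyloctahydro-2H-chromene F5. F5 is removed by preparative chromatography on a chiral stationary phase, and the absolute configuration is assigned by X-ray.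

**3. Step 6 (epoxidation).** The oxidant may attack the bromo enol ether or the β-face. Fallback that installs the oxirane before the enol ether exists, setting out from 6, passing through F1, F2 and F3 as in the fallback for step 5, and coming back at 12. Burgess dehydration of the propargylic carbinol of F3 gives (1S,2S,4S)-4-bromo-1,3,3-trimethyl-2-[(2Z)-3-methylpent-2-en-4-yn-1-yl]cyclohexan-1-ol F6. Shi epoxidation (fructose-derived ketone/Oxone, enantiomer chosen for the 2R,3S oxirane) gives (1S,2S,4S)-4-bromo-2-{[(2R,3S)-3-ethynyl-3-methyloxiran-2-yl]methyl}-1,3,3-trimethylcyclohexan-1-ol F7, with the face set by the reagent. Anti oxymercuration (7-exo-dig, Hg(OCOCF3)2) and NBS cleavage then close ring B and give 12.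

## Further compounds

F1 | step 5 | (4aS,6S,8aS)-6-bromo-2,5,5,8a-tetramethyl-4a,5,6,7,8,8a-hexahydro-4H-chromene | CC1(C)[C@@H](Br)CC[C@]2(C)OC(C)=CC[C@@H]12
F2 | step 5 | 4-[(1S,3S,6S)-3-bromo-6-hydroxy-2,2,6-trimethylcyclohexyl]butan-2-one | CC1(C)[C@@H](Br)CC[C@](C)(O)[C@H]1CCC(C)=O
F3 | step 5 | 5-[(1S,3S,6S)-3-bromo-6-hydroxy-2,2,6-trimethylcyclohexyl]-3-methylpent-1-yn-3-ol, both C3 epimers | CC1(C)[C@@H](Br)CC[C@](C)(O)[C@H]1CCC(C)(O)C#C
F4 | step 5 | (2E,5aS,7S,9aS)-7-bromo-2-(bromomethylidene)-3,6,6,9a-tetramethyldecahydro-1-benzoxepin-3-ol, both C3 epimers | CC1(C)[C@@H](Br)CC[C@]2(C)O/C(=C/Br)C(C)(O)CC[C@@H]12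
F5 | step 4 | (4aR,6R,8aR)-6-bromo-2-ethynyl-2,5,5,8a-tetramethyloctahydro-2H-chromene, both C2 epimers | CC1(C)[C@H](Br)CC[C@@]2(C)OC(C)(C#C)CC[C@H]12
F6 | step 6 | (1S,2S,4S)-4-bromo-1,3,3-trimethyl-2-[(2Z)-3-methylpent-2-en-4-yn-1-yl]cyclohexan-1-ol | CC1(C)[C@@H](Br)CC[C@](C)(O)[C@H]1C/C=C(/C)C#C
F7 | step 6 | (1S,2S,4S)-4-bromo-2-{[(2R,3S)-3-ethynyl-3-methyloxiran-2-yl]methyl}-1,3,3-trimethylcyclohexan-1-ol | CC1(C)[C@@H](Br)CC[C@](C)(O)[C@H]1C[C@H]2O[C@@]2(C)C#C
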